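The runs come from a simulation with made-up constants; scatter was added.

Early in Monday's run, at 15 °C, the target came slowly and then faster: 1.1% at 2.00 d and 3.0% at 4.00 d, which is 2.73 times the amount for twice the time. I took this lag (an induction period) as early growth with the square of time, a rough assumption, since the square asks for 4 times.

| setting | Saturday's | Monday's | red | ochre | blue | teal |
|---|---|---|---|---|---|---|
| starting material | 2 M | 2 M | 2.0 M | 2.0 M | 2.0 M | 2.0 M |
| partner | 1.4 M | 2.2 M | 1.00 M | 1.00 M | 1.00 M | 1.00 M |
| protic impurity | 0.10 M | 0.10 M | 0.100 M | 0.100 M | 0.100 M | 0.100 M |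
| temperature | −15 °C | 15 °C | 40 °C |  | 15 °C | −10 °C |
| remark | run made earlier | run made earlier |  | at 40 °C until 20 h, from then on at −10 °C |  |  |
| time |  |  | 2.5 d | 2.5 d | 2.5 d | 2.5 d |

| run | time / d | target / % |
|---|---|---|
| Saturday's | 2.08 | 0.1 |
| Saturday's | 6.00 | 0 |
| Saturday's | 10.0 | 0.6 |
| Saturday's | 15.0 | 0 |
| Saturday's | 25.0 | 0.2 |
| Saturday's | 30.0 | 0 |
| Saturday's | 40.0 | 0.3 |
| Monday's | 0.417 | 0.3 |
| Monday's | 1.25 | 0.6 |
| Monday's | 2.00 | 1.1 |
| Monday's | 4.00 | 3.0 |
| Monday's | 6.00 | 5.4 |
| Monday's | 8.00 | 6.4 |

(standard deviation of a reading: 0.3 percentage points)

- the best flask by amount of target, in percent of the starting material charged; "all alike" if 1.5 percentage points covers them all (red / ochre / blue / teal / all alike)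
- amount of target at the end, in percent of the starting material charged, red
- amount of target at the end, in percent of the starting material charged, ochre
- amount of target at the end, in percent of the starting material charged, blue
- amount of target at the end, in percent of the starting material charged, teal



I kept 28.3 d as the square-law time: the time at which a target growing with the square of time, taken from Monday's reading at 2.00 d and scaled in proportion to [partner] down to 1.00 M, reaches the whole charge. The amount at any early time is then the square of that time over the square-law time. The reading under it carries a scatter of 27.3%, and the proportion to [partner] is my assumption. For blue, at Monday's temperature, it gave me 0.781%. Saturday's last reading, 0.3% at 40.0 d, is about one scatter, so I took it as a high figure for the target, which gives a short square-law time at −15 °C, 864 d, scaled the same way. Interpolating the logarithm of this time by degrees put teal a factor of 17.3 above blue's time, at 490 d, hence 0.00262% there. For red the same rule gave 233%, more than the charge, so I gave no number for red.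

The forecast named red as best, with red 9%, ochre 3.5%, blue 0.7% and teal 0.05%: “It gives 7% if capped and 13% if not, so I guess 9%.” My blue stood a little above its figure.

The flasks gave red 19.5%, ochre 10.4%, blue 0.704% and teal 0%, with red the best.

    starting material + partner ⇌ intermediate (K = 12.0 /M, k = 0.0730 /M/h, Ea = 62.0 kJ/mol, ΔH = −48.0 kJ/mol)
    intermediate ⇌ target + released group (K = 1.90 M, k = 0.0270 /h, Ea = 110 kJ/mol, ΔH = −47.0 kJ/mol)
    starting material + protic impurity → quenched substrate (k = 0.450 /M/h, Ea = 63.0 kJ/mol)
    intermediate → side product (k = 0.0280 /h, Ea = 111 kJ/mol)
    (constants at 40 °C)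

Red and ochre came out 10 percentage points and 6.9 points above the forecast; ochre already held 10.4% target at 0.833 d. Blue, at 0.704% against my 0.781%, had not come to rest: at 25.0 d it holds 12.5% target, where the square-law time gives 78.0%, with partner down to 1.31% of its charge. Red had not come to rest either: by 25.0 d its target falls to 8.44% while side product climbs from 23.7% to 41.1%. Ochre's target stands at 10.5% at 25.0 d, against 10.4% at the end.

For teal read at 6.0 d, the square-law time, 28.3 d times the factor 17.3, gives 0.0151%, below the scatter. The computed amount is 0.00640%.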